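**Plan**
- Cuts, in order: C2′–phenyl (Suzuki coupling of a lactone-derived ketene acetal phosphate); O1′ out of the C8a′–C2′ link; the acyl–aryl bond of the resulting indanone (Friedel–Crafts); C4′–aryl (aryl Grignard addition to an alkylidene Meldrum's acid); C4′=C3′ (Knoevenagel); the formyl carbon on C1 (Wittig homologation of a C1 ketone).
- Enabling feature: in the pyran ring O1′ lies between the aromatic carbon C8a′ and C2′, so the benzopyranone is a 4,6,7-trimethoxyindan-1-one with one oxygen inserted into its C1–C7a bond. The indanone already holds C4′, C3′, C2′ and the arene, and C7a (future C8a′) is an aryl carbon with an ortho methoxy group, the better migrating terminus.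
- Forward ring order: ring B comes from (+)-dihydrocarvone; ring A is annulated, then re-oxidised with singlet oxygen (C1=O, C4–OH); the five-membered ketone ring is closed onto the arene, expanded by one oxygen to the six-membered lactone, and the C2′ phenyl is attached last.
- Stereochemistry: C7 from the chiral pool; C10 from the (R)-1-phenylethylamine auxiliary; C5 from dissolving-metal reduction; C4 from α-face singlet-oxygen attack; C1 by equilibration to the equatorial aldehyde; C4′ by A(1,3)-controlled aryl addition anti to C10.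

Key step: step 15

Remarks on the chemistry:
- Eudesmane locants C1–C15 and primed chromene locants are used throughout.
- Commercial (+)-dihydrocarvone is a C2-epimeric mixture of the 5R series; both epimers give the same enamine in step 1, so the mixture is used as such.
- The benzylic carbon keeps one spatial arrangement from step 12 onward. It is R in acid 22, indanone 24 and lactone 26 (eudesmane C1 outranks the ring CH2) and S in 21, 27, 29 and 30 (C3′ or the Meldrum's carbon outranks eudesmane C1).

Step 1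
Reactants: 1 (2R,5R)-(+)-dihydrocarvone; 2 pent-1-en-3-one (ethyl vinyl ketone)
Product: 5 (2S,5R)-2-methyl-2-(3-oxopentyl)-5-(prop-1-en-2-yl)cyclohexan-1-one, via dihydrocarvone N-[(R)-1-phenylethyl]imine 3 (not isolated), via Michael-adduct imine 4 (not isolated)
Conditions: (R)-1-phenylethylamine, toluene, reflux (Dean–Stark); then 2, THF, 40 °C; then 10% aq. AcOH, rt
Reagents that add atoms: water, O
Why: Deracemising Michael addition of a chiral imine: the secondary enamine tautomer of 3 should add to the enone at its more substituted α-carbon through a chair-like aza-ene transition state on the face anti to the phenyl group of the (R)-auxiliary, which sets C10 (2S, methyl cis to isopropenyl) whatever the C2 configuration of 1, and mild acid hydrolysis then releases the diketone.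

Step 2
Reactants: 5 (2S,5R)-2-methyl-2-(3-oxopentyl)-5-(prop-1-en-2-yl)cyclohexan-1-one
Product: 6 (+)-α-cyperone, (4aS,7R)-1,4a-dimethyl-7-(prop-1-en-2-yl)-4,4a,5,6,7,8-hexahydronaphthalen-2(3H)-one
Conditions: NaOMe (cat.), MeOH, rt to 50 °C
Reagents that add atoms: none
Why: Intramolecular aldol condensation (second stage of the Robinson annulation) of the ethyl ketone onto the ring carbonyl with dehydration should close ring A as the tetrasubstituted enone without touching the quaternary C10.

Step 3
Reactants: 6 (+)-α-cyperone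
Product: 7 (4βH,5αH)-eudesm-11-en-3-one (trans-decalin; C4 methyl α and equatorial)
Conditions: Li, NH3(l)/THF, t-BuOH (1 equiv), −78 °C; then NH4Cl
Reagents that add atoms: none
Why: Dissolving-metal (Birch-type) enone reduction: protonation of the β-carbanion at C5 should give the trans ring fusion (5α-H), protonation of the enolate places the C4 methyl equatorial, and the isolated isopropenyl alkene is not reduced.

Step 4
Reactants: 7 (4βH,5αH)-eudesm-11-en-3-one
Product: 9 (4βH,5αH)-eudesma-1,11-dien-3-one, via trimethylsilyl enol ether 8 (not isolated)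
Conditions: LiN(i-Pr)2, THF, −78 °C, then Me3SiCl; then Pd(OAc)2 (1 equiv), MeCN, rt
Reagents that add atoms: none
Why: Kinetic deprotonation at the C2 methylene rather than the C4 methine followed by Saegusa–Ito dehydrosilylation should place the new double bond at C1=C2 only.

Step 5
Reactants: 9 (4βH,5αH)-eudesma-1,11-dien-3-one
Product: 10 5αH-eudesma-1,3,11-trien-3-yl trifluoromethanesulfonate
Conditions: KN(SiMe3)2, THF, −78 °C; then PhNTf2, −78 to 0 °C
Reagents that add atoms: N-phenylbis(trifluoromethanesulfonimide), O=S(=O)(N(c1ccccc1)S(=O)(=O)C(F)(F)F)C(F)(F)F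
Why: Enol triflate formation: the axial C4–H is the only enolisable hydrogen of 9 (C2 is vinylic, C10 quaternary), so α′-deprotonation gives the cross-conjugated dienolate, which is triflated on oxygen.

Step 6
Reactants: 10 5αH-eudesma-1,3,11-trien-3-yl trifluoromethanesulfonate
Product: 11 5αH-eudesma-1,3,11-triene
Conditions: Pd(OAc)2 (cat.), PPh3, n-Bu3N, HCO2H, DMF, 60 °C
Reagents that add atoms: none
Why: Palladium-catalysed formate reduction of the dienyl triflate (oxidative addition, formate-to-hydride exchange with loss of CO2, reductive elimination) should replace OTf by H and leave the isopropenyl group alone.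

Step 7
Reactants: 11 5αH-eudesma-1,3,11-triene
Product: 13 4α-hydroxy-5αH-eudesma-2,11-dien-1-one, via 1α,4α-endoperoxide 12 (not isolated)
Conditions: O2, tetraphenylporphyrin (cat.), visible light, CH2Cl2, −20 °C; then DBU (cat.), 0 °C to rt
Reagents that add atoms: dioxygen, O=O
Why: The cisoid ring-A diene should take up singlet oxygen in a [4+2] cycloaddition on the α face, anti to the C10 angular methyl and much faster than the isopropenyl group undergoes the ene reaction, and base-induced Kornblum–DeLaMare rearrangement (removal of the only peroxide-bearing C–H, at C1) then gives the C1 ketone and the tertiary 4α-alcohol, which sets C4.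

Step 8
Reactants: 13 4α-hydroxy-5αH-eudesma-2,11-dien-1-one
Product: 14 4α-(triethylsilyloxy)-5αH-eudesma-2,11-dien-1-one
Conditions: Et3SiOTf, 2,6-lutidine, CH2Cl2, −78 to 0 °C
Reagents that add atoms: triethylsilyl trifluoromethanesulfonate, CC[Si](CC)(CC)OS(=O)(=O)C(F)(F)F
Why: Silylation of the tertiary alcohol is clean at this stage because enone 13 has no enolisable hydrogen (C2 vinylic, C4 and C10 quaternary).

Step 9
Reactants: 14 4α-(triethylsilyloxy)-5αH-eudesma-2,11-dien-1-one
Product: 15 4α-(triethylsilyloxy)-5αH-eudesm-11-en-1-one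
Conditions: [(Ph3P)CuH]6, toluene, degassed H2O, rt
Reagents that add atoms: none
Why: Copper hydride conjugate reduction (1,4-hydride delivery, then protonation of the copper enolate) should saturate C2=C3 chemoselectively beside the isolated isopropenyl alkene.

Step 10
Reactants: 15 4α-(triethylsilyloxy)-5αH-eudesm-11-en-1-one
Product: 17 4α-(triethylsilyloxy)-5αH-eudesm-11-ene-1β-carbaldehyde, via methyl enol ether 16 (not isolated)
Conditions: Ph3P(Cl)CH2OMe, KN(SiMe3)2, THF, 0 to 45 °C; then 0.5 M HCl, THF, 0 °C; then K2CO3 (cat.), MeOH, rt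
Reagents that add atoms: (methoxymethyl)triphenylphosphonium chloride, COC[P+](c1ccccc1)(c1ccccc1)c1ccccc1.[Cl-]; water, O
Why: Wittig methoxymethylenation of the hindered ketone, enol-ether hydrolysis and base equilibration should give the one-carbon homologue with C1 set thermodynamically (equatorial 1β-formyl), the same epimer that protonation of the enol ether from the α face, away from the axial C10 methyl, produces.

Step 11
Reactants: 17 4α-(triethylsilyloxy)-5αH-eudesm-11-ene-1β-carbaldehyde
Product: 18 5-{[4α-(triethylsilyloxy)-5αH-eudesm-11-en-1β-yl]methylidene}-2,2-dimethyl-1,3-dioxane-4,6-dione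
Conditions: Meldrum's acid, piperidinium acetate (cat.), toluene, 4 Å molecular sieves, rt
Reagents that add atoms: 2,2-dimethyl-1,3-dioxane-4,6-dione (Meldrum's acid), CC1(C)OC(=O)CC(=O)O1
Why: Knoevenagel condensation of the α-branched aldehyde with the highly C–H-acidic dione should give the doubly activated alkene, and the equatorial C1 configuration is the thermodynamic one under the amine catalysis.

Step 12
Reactants: 18 alkylidene Meldrum's acid; 19 1-bromo-2,4,5-trimethoxybenzene
Product: 21 5-{(S)-[4α-(triethylsilyloxy)-5αH-eudesm-11-en-1β-yl](2,4,5-trimethoxyphenyl)methyl}-2,2-dimethyl-1,3-dioxane-4,6-dione, via 2,4,5-trimethoxyphenylmagnesium bromide 20 (not isolated)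
Conditions: 19, Mg, THF, 50 °C; then 18, THF, −40 to 0 °C; then aq. NH4Cl
Reagents that add atoms: none
Why: Conjugate addition of an aryl Grignard reagent to an alkylidene Meldrum's acid: the carbonyl cis to C1 enforces, through A(1,3) strain, the rotamer with C1–H in the alkene plane, so the two faces are flanked by C2 (CH2) and by the quaternary C10 with its axial methyl, and the aryl group should add anti to C10, which sets C4′ in the required sense.

Step 13
Reactants: 21 aryl adduct of the Meldrum's acid
Product: 22 (3R)-3-[4α-(triethylsilyloxy)-5αH-eudesm-11-en-1β-yl]-3-(2,4,5-trimethoxyphenyl)propanoic acid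
Conditions: pyridine/H2O (10:1), 100 °C
Reagents that add atoms: water, O
Why: Hydrolytic ring opening of the monosubstituted Meldrum's acid and decarboxylation of the malonic half-acid (loss of acetone and CO2) should give the monoacid under buffered conditions that spare the silyl ether and leave the β-stereocentre untouched.

Step 14
Reactants: 22 (3R)-3-aryl-3-eudesmanylpropanoic acid
Product: 24 (3R)-3-[4α-(triethylsilyloxy)-5αH-eudesm-11-en-1β-yl]-4,6,7-trimethoxyindan-1-one, via acid chloride 23 (not isolated)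
Conditions: 1-chloro-N,N,2-trimethylprop-1-en-1-amine, CH2Cl2, 0 °C to rt; then SnCl4, 2,6-di-tert-butyl-4-methylpyridine, CH2Cl2, −78 to −30 °C
Reagents that add atoms: none
Why: The neutral chloroenamine makes the acid chloride without free HCl, and SnCl4 then triggers intramolecular Friedel–Crafts acylation at the only free ortho position of the aryl group (ortho to a methoxy group), closing the five-membered ketone ring while low temperature and the hindered pyridine protect the isopropenyl group and the silyl ether.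

Step 15
Reactants: 24 (3R)-3-[4α-(triethylsilyloxy)-5αH-eudesm-11-en-1β-yl]-4,6,7-trimethoxyindan-1-one
Product: 26 (4R)-4-[4α-(triethylsilyloxy)-5αH-eudesm-11-en-1β-yl]-5,7,8-trimethoxychroman-2-one, via bis-silylated Criegee adduct 25 (not isolated)
Conditions: Me3SiOOSiMe3, Me3SiOTf (cat.), 2,6-di-tert-butyl-4-methylpyridine (cat.), CH2Cl2, −40 to 0 °C
Reagents that add atoms: bis(trimethylsilyl) peroxide, C[Si](C)(C)OO[Si](C)(C)C
Why: Me3SiOTf silylates the indanone carbonyl, the silyl peroxide adds to C1 to give the Criegee adduct 25, and the C1–C7a bond antiperiplanar to the O–O bond shifts from carbon to oxygen with loss of Me3SiOSiMe3. The closest known reaction type is the Baeyer–Villiger oxidation of 1-indanones to 3,4-dihydrocoumarins with aryl migration, run here in the Lewis-acid/silyl-peroxide variant used for ketones that carry alkenes. No ring is closed from an open chain: the six-membered lactone arises by one-atom expansion of the five-membered ketone through the 1,2-shift of C7a, which forms the O1′–C8a′ bond. No stereocentre is created, and C4′ lies outside the migrating bond and keeps its configuration. The step needs aryl rather than CH2 migration, which the aryl carbon C7a with its ortho methoxy group secures over the primary C2 methylene. It also needs attack at C=O rather than at the isopropenyl C=C or the arene, which the aprotic silyl peroxide (oxygen delivered only through the carbonyl adduct) and the hindered-pyridine buffer secure.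

Step 16
Reactants: 26 (4R)-4-eudesmanyl-5,7,8-trimethoxychroman-2-one
Product: 27 (4S)-4-[4α-(triethylsilyloxy)-5αH-eudesm-11-en-1β-yl]-5,7,8-trimethoxy-4H-chromen-2-yl diphenyl phosphate
Conditions: (PhO)2P(O)Cl, HMPA, THF, −78 °C, KN(SiMe3)2 added last
Reagents that add atoms: diphenyl chlorophosphate, O=P(Cl)(Oc1ccccc1)Oc1ccccc1
Why: Lactone enol phosphate formation: deprotonation at C3 in the presence of the chlorophosphate should trap the enolate on oxygen as the ketene acetal phosphate before it can fragment or condense, and C4′ is adjacent to but not part of the enolate.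

Step 17
Reactants: 27 ketene acetal phosphate; 28 phenylboronic acid
Product: 29 (4S)-4-[4α-(triethylsilyloxy)-5αH-eudesm-11-en-1β-yl]-5,7,8-trimethoxy-2-phenyl-4H-chromene
Conditions: Pd(PPh3)4 (cat.), 2 M aq. Na2CO3, DME, 75 °C
Reagents that add atoms: none
Why: Suzuki–Miyaura coupling: oxidative addition of zerovalent palladium into the C2′–O(phosphate) bond, transmetalation with the phenylboronate and reductive elimination should install the C2′ phenyl group and complete the 4H-chromene.

Step 18
Reactants: 29 silyl-protected chromene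
Product: 30 target, (4′S)-4′-(4α-hydroxy-5αH-eudesm-11-en-1β-yl)-5′,7′,8′-trimethoxy-2′-phenyl-4′H-chromene
Conditions: Bu4NF, THF, rt to 40 °C
Reagents that add atoms: none
Why: Fluoride-mediated desilylation should free the tertiary 4α-alcohol under non-acidic conditions that the acid-sensitive enol ether of the 4H-chromene tolerates.

**Compound list**

1 | (2R,5R)-2-methyl-5-(prop-1-en-2-yl)cyclohexan-1-one, (+)-dihydrocarvone (commercial material also contains the 2S epimer) | C=C(C)[C@@H]1CC[C@@H](C)C(=O)C1 | starting material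
2 | pent-1-en-3-one (ethyl vinyl ketone) | C=CC(=O)CC | starting material
3 | N-[(R)-1-phenylethyl]imine of dihydrocarvone (C2 not fixed; reacts as the secondary enamine) | C=C(C)[C@@H]1CCC(C)C(=N[C@H](C)c2ccccc2)C1 | intermediate (not isolated)
4 | N-[(R)-1-phenylethyl]imine of (2S,5R)-2-methyl-2-(3-oxopentyl)-5-(prop-1-en-2-yl)cyclohexanone | C=C(C)[C@@H]1CC[C@@](C)(CCC(=O)CC)C(=N[C@H](C)c2ccccc2)C1 | intermediate (not isolated)
5 | (2S,5R)-2-methyl-2-(3-oxopentyl)-5-(prop-1-en-2-yl)cyclohexan-1-one (methyl cis to isopropenyl) | C=C(C)[C@@H]1CC[C@@](C)(CCC(=O)CC)C(=O)C1 | intermediate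
6 | (+)-α-cyperone, eudesma-4,11-dien-3-one (4aS,7R) | C=C(C)[C@@H]1CC[C@@]2(C)CCC(=O)C(C)=C2C1 | intermediate
7 | (4βH,5αH)-eudesm-11-en-3-one (trans-fused; C4 methyl α) | C=C(C)[C@@H]1CC[C@]2(C)[C@@H](C1)[C@H](C)C(=O)CC2 | intermediate
8 | 3-(trimethylsilyloxy)-(4βH,5αH)-eudesma-2,11-diene | C=C(C)[C@@H]1CC[C@]2(C)[C@@H](C1)[C@H](C)C(O[Si](C)(C)C)=CC2 | intermediate (not isolated)
9 | (4βH,5αH)-eudesma-1,11-dien-3-one | C=C(C)[C@@H]1CC[C@]2(C)[C@@H](C1)[C@H](C)C(=O)C=C2 | intermediate
10 | 5αH-eudesma-1,3,11-trien-3-yl trifluoromethanesulfonate | C=C(C)[C@@H]1CC[C@]2(C)[C@@H](C1)C(C)=C(OS(=O)(=O)C(F)(F)F)C=C2 | intermediate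
11 | 5αH-eudesma-1,3,11-triene | C=C(C)[C@@H]1CC[C@]2(C)[C@@H](C1)C(C)=CC=C2 | intermediate
12 | 1α,4α-epidioxy-5αH-eudesma-2,11-diene | C=C(C)[C@@H]1CC[C@]2(C)[C@@H](C1)[C@]3(C)OO[C@H]2C=C3 | intermediate (not isolated)
13 | 4α-hydroxy-5αH-eudesma-2,11-dien-1-one | C=C(C)[C@@H]1CC[C@]2(C)[C@@H](C1)[C@](C)(O)C=CC2=O | intermediate
14 | 4α-(triethylsilyloxy)-5αH-eudesma-2,11-dien-1-one | C=C(C)[C@@H]1CC[C@]2(C)[C@@H](C1)[C@](C)(O[Si](CC)(CC)CC)C=CC2=O | intermediate
15 | 4α-(triethylsilyloxy)-5αH-eudesm-11-en-1-one | C=C(C)[C@@H]1CC[C@]2(C)[C@@H](C1)[C@](C)(O[Si](CC)(CC)CC)CCC2=O | intermediate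
16 | 1-(methoxymethylidene)-4α-(triethylsilyloxy)-5αH-eudesm-11-ene (E/Z mixture) | C=C(C)[C@@H]1CC[C@]2(C)[C@@H](C1)[C@](C)(O[Si](CC)(CC)CC)CCC2=COC | intermediate (not isolated)
17 | 4α-(triethylsilyloxy)-5αH-eudesm-11-ene-1β-carbaldehyde (1α-H; formyl equatorial) | C=C(C)[C@@H]1CC[C@]2(C)[C@@H](C1)[C@](C)(O[Si](CC)(CC)CC)CC[C@H]2C=O | intermediate
18 | 5-{[4α-(triethylsilyloxy)-5αH-eudesm-11-en-1β-yl]methylidene}-2,2-dimethyl-1,3-dioxane-4,6-dione | C=C(C)[C@@H]1CC[C@]2(C)[C@@H](C1)[C@](C)(O[Si](CC)(CC)CC)CC[C@H]2C=C1C(=O)OC(C)(C)OC1=O | intermediate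
19 | 1-bromo-2,4,5-trimethoxybenzene | COc1cc(OC)c(OC)cc1Br | starting material
20 | 2,4,5-trimethoxyphenylmagnesium bromide | COc1cc(OC)c(OC)cc1[Mg]Br | intermediate (not isolated)
21 | 5-{(S)-[4α-(triethylsilyloxy)-5αH-eudesm-11-en-1β-yl](2,4,5-trimethoxyphenyl)methyl}-2,2-dimethyl-1,3-dioxane-4,6-dione | C=C(C)[C@@H]1CC[C@]2(C)[C@@H](C1)[C@](C)(O[Si](CC)(CC)CC)CC[C@H]2[C@@H](C1C(=O)OC(C)(C)OC1=O)c1cc(OC)c(OC)cc1OC | intermediate
22 | (3R)-3-[4α-(triethylsilyloxy)-5αH-eudesm-11-en-1β-yl]-3-(2,4,5-trimethoxyphenyl)propanoic acid | C=C(C)[C@@H]1CC[C@]2(C)[C@@H](C1)[C@](C)(O[Si](CC)(CC)CC)CC[C@H]2[C@@H](CC(=O)O)c1cc(OC)c(OC)cc1OC | intermediate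
23 | (3R)-3-[4α-(triethylsilyloxy)-5αH-eudesm-11-en-1β-yl]-3-(2,4,5-trimethoxyphenyl)propanoyl chloride | C=C(C)[C@@H]1CC[C@]2(C)[C@@H](C1)[C@](C)(O[Si](CC)(CC)CC)CC[C@H]2[C@@H](CC(=O)Cl)c1cc(OC)c(OC)cc1OC | intermediate (not isolated)
24 | (3R)-3-[4α-(triethylsilyloxy)-5αH-eudesm-11-en-1β-yl]-4,6,7-trimethoxyindan-1-one | C=C(C)[C@@H]1CC[C@]2(C)[C@@H](C1)[C@](C)(O[Si](CC)(CC)CC)CC[C@H]2[C@H]1CC(=O)c2c(OC)c(OC)cc(OC)c21 | intermediate
25 | Criegee adduct of 24: 1-(trimethylsilyloxy)-1-(trimethylsilylperoxy)indane (C1 epimers) | C=C(C)[C@@H]1CC[C@]2(C)[C@@H](C1)[C@](C)(O[Si](CC)(CC)CC)CC[C@H]2[C@H]1CC(O[Si](C)(C)C)(OO[Si](C)(C)C)c2c(OC)c(OC)cc(OC)c21 | intermediate (not isolated)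
26 | (4R)-4-[4α-(triethylsilyloxy)-5αH-eudesm-11-en-1β-yl]-5,7,8-trimethoxychroman-2-one | C=C(C)[C@@H]1CC[C@]2(C)[C@@H](C1)[C@](C)(O[Si](CC)(CC)CC)CC[C@H]2[C@H]1CC(=O)Oc2c(OC)c(OC)cc(OC)c21 | intermediate
27 | (4S)-4-[4α-(triethylsilyloxy)-5αH-eudesm-11-en-1β-yl]-5,7,8-trimethoxy-4H-chromen-2-yl diphenyl phosphate | C=C(C)[C@@H]1CC[C@]2(C)[C@@H](C1)[C@](C)(O[Si](CC)(CC)CC)CC[C@H]2[C@H]1C=C(OP(=O)(Oc3ccccc3)Oc3ccccc3)Oc2c(OC)c(OC)cc(OC)c21 | intermediate
28 | phenylboronic acid | OB(O)c1ccccc1 | starting material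
29 | (4S)-4-[4α-(triethylsilyloxy)-5αH-eudesm-11-en-1β-yl]-5,7,8-trimethoxy-2-phenyl-4H-chromene | C=C(C)[C@@H]1CC[C@]2(C)[C@@H](C1)[C@](C)(O[Si](CC)(CC)CC)CC[C@H]2[C@H]1C=C(c3ccccc3)Oc2c(OC)c(OC)cc(OC)c21 | intermediate
30 | (4′S)-4′-(4α-hydroxy-5αH-eudesm-11-en-1β-yl)-5′,7′,8′-trimethoxy-2′-phenyl-4′H-chromene | C=C(C)[C@@H]1CC[C@]2(C)[C@@H](C1)[C@](C)(O)CC[C@H]2[C@H]1C=C(c2ccccc2)Oc2c(OC)c(OC)cc(OC)c21 | target

**Step count**
Total: 18 steps. Longest linear sequence: 18 steps (1 to 30; 19 and 28 enter as purchased materials).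

**Steps most likely to fail**

Step 15 (key step). The silyl peroxide may fail to add to the ortho-methoxylated aryl ketone at temperatures the Lewis acid allows, or electrophilic oxidation of the trimethoxyarene may outrun carbonyl addition. The fallback sets out from indanone 24 and returns at lactone 26. A buffered peracid (mCPBA, Na2HPO4, CH2Cl2, 0 °C to rt) would carry out the same aryl-migrating oxygen insertion while also epoxidising the isopropenyl group, giving the 11,12-epoxy lactone F1. The alkene would then be restored by rhodium-carbenoid deoxygenation of the epoxide (dimethyl diazomalonate, Rh2(OAc)4 cat., toluene, 80 °C), which gives 26.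

Step 12. Facial discrimination in the aryl addition may be too low, or the Grignard reagent may deprotonate the γ-position of the alkylidene instead of adding. The fallback sets out from aldehyde 17 and returns at acid 22, with catalyst control in place of substrate control. Wittig olefination of 17 (Ph3P=CHCO2Me, toluene, 90 °C) would give the (E)-enoate F2. 2,4,5-Trimethoxyphenylboronic acid F3 would be made from 19 (n-BuLi, THF, −78 °C; B(O-i-Pr)3; aq. HCl). A Hayashi–Miyaura 1,4-addition of F3 to F2 with [Rh(OH)((R)-BINAP)]2 (dioxane/H2O, 60 °C) would give the methyl ester F4. The (R)-ligand is chosen because, by the usual facial model for (E)-enoates, it delivers aryl to the face the substrate also prefers. Saponification (LiOH, THF/MeOH/H2O) would then give 22.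

Step 16. The aryl-ester enolate may fragment to a ketene and phenoxide, phosphorylate on carbon, or the ketene acetal phosphate may hydrolyse on isolation. The fallback sets out from lactone 26 and returns at chromene 29, bringing in the phenyl group as a nucleophile. Ring opening of 26 with MeNHOMe·HCl and i-PrMgCl (THF, −20 °C) would give the phenolic Weinreb amide F5. PhMgBr (excess, THF, 0 °C; the phenol carried as its magnesium salt) would give the 2′-hydroxyaryl ketone F6, in equilibrium with its lactol. Cyclodehydration (PPTS cat., toluene, 4 Å molecular sieves, 70 °C) would close the enol ether and give 29.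

**Further compounds**

F1 | step 15 | 11,12-epoxide of lactone 26 (C11 epimers) | CC1(CO1)[C@@H]2CC[C@]3(C)[C@@H](C2)[C@](C)(O[Si](CC)(CC)CC)CC[C@H]3[C@H]2CC(=O)Oc3c(OC)c(OC)cc(OC)c32
F2 | step 12 | methyl (E)-3-[4α-(triethylsilyloxy)-5αH-eudesm-11-en-1β-yl]prop-2-enoate | C=C(C)[C@@H]1CC[C@]2(C)[C@@H](C1)[C@](C)(O[Si](CC)(CC)CC)CC[C@H]2/C=C/C(=O)OC
F3 | step 12 | 2,4,5-trimethoxyphenylboronic acid | OB(O)c1cc(OC)c(OC)cc1OC
F4 | step 12 | methyl (3R)-3-[4α-(triethylsilyloxy)-5αH-eudesm-11-en-1β-yl]-3-(2,4,5-trimethoxyphenyl)propanoate | C=C(C)[C@@H]1CC[C@]2(C)[C@@H](C1)[C@](C)(O[Si](CC)(CC)CC)CC[C@H]2[C@@H](CC(=O)OC)c1cc(OC)c(OC)cc1OC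
F5 | step 16 | (3R)-3-[4α-(triethylsilyloxy)-5αH-eudesm-11-en-1β-yl]-3-(2-hydroxy-3,4,6-trimethoxyphenyl)-N-methoxy-N-methylpropanamide | C=C(C)[C@@H]1CC[C@]2(C)[C@@H](C1)[C@](C)(O[Si](CC)(CC)CC)CC[C@H]2[C@@H](CC(=O)N(C)OC)c1c(OC)cc(OC)c(OC)c1O
F6 | step 16 | (3R)-3-[4α-(triethylsilyloxy)-5αH-eudesm-11-en-1β-yl]-3-(2-hydroxy-3,4,6-trimethoxyphenyl)-1-phenylpropan-1-one | C=C(C)[C@@H]1CC[C@]2(C)[C@@H](C1)[C@](C)(O[Si](CC)(CC)CC)CC[C@H]2[C@@H](CC(=O)c1ccccc1)c1c(OC)cc(OC)c(OC)c1O
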